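**Retrosynthetic overview**

- The target 14 has one ring, a cyclohex-2-enone numbered C1(=O)–C2=C3–C4–C5–C6 with the nonadecyl chain on C3. The plan rests on this enone: C2, C1 and C6 come from an acetoacetate unit, and C3, C4 and C5 from a vinyl ketone whose carbonyl carbon (C3) already bears the chain.
- Last disconnection: the C6–CO2Et bond, by hydrolysis and decarboxylation of β-keto ester 12.
- Key disconnection: C5–C6 (Michael addition) and C2=C3 (intramolecular Wittig) lead back to ylide 4 and enone 10. The single ring is formed in this step.
- Ylide 4 comes from ethyl 4-chloroacetoacetate and triphenylphosphine. Enone 10 comes from icosanoic acid through its Weinreb amide and vinylmagnesium bromide.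

Key step: step 5

Remark: the target is achiral. The only stereocentre on the route (the ester-bearing carbon of 12 and 13) is made racemic and is removed in step 6.

**Route**

Step 1
Reactants: 1 ethyl 4-chloroacetoacetate; 2 triphenylphosphine
Product: 3 (4-ethoxy-2,4-dioxobutyl)triphenylphosphonium chloride
Conditions: THF, reflux; the salt is filtered off
Reagents that add atoms: none
Why: SN2 quaternisation of the phosphine by the primary α-chloro ketone should give the phosphonium salt, which precipitates and leaves the β-keto ester untouched.

Step 2
Reactants: 3 (4-ethoxy-2,4-dioxobutyl)triphenylphosphonium chloride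
Product: 4 ethyl 3-oxo-4-(triphenylphosphoranylidene)butanoate
Conditions: Na2CO3, H2O/CH2Cl2, rt
Reagents that add atoms: none
Why: Ylide formation by deprotonation of the acyl-activated P–CH2 group needs only aqueous carbonate, which is too mild to hydrolyse the ester, and the stabilised ylide is stable to water and can be isolated.

Step 3
Reactants: 5 icosanoic acid
Product: 7 N-methoxy-N-methylicosanamide, via icosanoyl chloride 6 (not isolated)
Conditions: (COCl)2, cat. DMF, CH2Cl2, 0 °C to rt; then MeNH(OMe)·HCl, Et3N, CH2Cl2, 0 °C to rt
Reagents that add atoms: N,O-dimethylhydroxylamine hydrochloride, CNOC.Cl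
Why: Acid chloride formation under Vilsmeier catalysis followed by N-acylation of the hydroxylamine (Weinreb amide synthesis) is routine for a saturated fatty acid with no other functional group.

Step 4
Reactants: 7 N-methoxy-N-methylicosanamide; 8 vinylmagnesium bromide
Product: 10 docos-1-en-3-one, via tetrahedral bromomagnesium adduct 9 (not isolated)
Conditions: CH2=CHMgBr (1.5 equiv), THF, 0 °C; inverse quench into cold 1 M HCl; the enone is kept cold and used promptly
Reagents that add atoms: none
Why: In the Weinreb ketone synthesis the chelated adduct 9 does not collapse before the quench, so only one vinyl group is added, and the acidic inverse quench protonates the released amine before it can add to the vinyl ketone.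

Step 5
Reactants: 4 ethyl 3-oxo-4-(triphenylphosphoranylidene)butanoate; 10 docos-1-en-3-one
Product: 12 ethyl 4-nonadecyl-2-oxocyclohex-3-ene-1-carboxylate (racemic), via open-chain Michael adduct 11 (not isolated)
Conditions: 4 (1.1 equiv), NaH (1.1 equiv), THF, 0 °C; slow addition of 10, 0 °C to rt; then reflux; AcOH quench
Reagents that add atoms: none
Why: NaH removes the proton at the carbon between ketone and ester of 4, and this carbanion adds in a Michael reaction to the unsubstituted β-carbon of 10, forming the ring bond C5–C6 and giving 11. In 11 the acyl-stabilised ylide carbon is placed for a 6-exo-trig attack on the chain ketone, and on heating the intramolecular Wittig olefination forms C2=C3 through an oxaphosphetane that loses triphenylphosphine oxide, which closes the only ring. The closest known reaction type is the tandem Michael–Wittig [3+3] cyclohexenone annulation of 4-(triphenylphosphoranylidene)acetoacetates with α,β-unsaturated aldehydes and ketones. The one new stereocentre (the ester-bearing carbon of 12) forms racemic, is enolisable and is deleted in step 6, so it needs no control. The step needs site selectivity in both bond formations: the Michael addition goes through the more basic, last-formed carbanion and not through the ylide carbon, and the ring can close only where phosphorus sits, so the chain ends on the β-carbon of the enone and an aldol closure through the chain α-CH2, which would give the 3-methyl-2-octadecyl isomer, has no pathway. A full equivalent of NaH is used because 12 is a more acidic β-keto ester than 4 and would stop a base-catalytic chain, and slow addition of 10 to a slight excess of the anion keeps oligomerisation of the vinyl ketone and double addition low.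

Step 6
Reactants: 12 ethyl 4-nonadecyl-2-oxocyclohex-3-ene-1-carboxylate (racemic)
Product: 14 3-nonadecylcyclohex-2-en-1-one, via beta-keto acid 13 (not isolated)
Conditions: KOH (3 equiv), EtOH/THF/H2O, 50 °C; then 2 M HCl to pH 1, 60 °C
Reagents that add atoms: none
Why: Saponification of the β-keto ester and acid-induced decarboxylation of the β-keto acid through the six-membered cyclic transition state (ketonic hydrolysis) should leave the conjugated 3-alkylcyclohexenone, which is the thermodynamically favoured enone isomer.

**Compound list**

1 | ethyl 4-chloroacetoacetate (ethyl 4-chloro-3-oxobutanoate) | CCOC(=O)CC(=O)CCl | starting material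
2 | triphenylphosphine | c1ccc(cc1)P(c1ccccc1)c1ccccc1 | starting material
3 | (4-ethoxy-2,4-dioxobutyl)triphenylphosphonium chloride | CCOC(=O)CC(=O)C[P+](c1ccccc1)(c1ccccc1)c1ccccc1.[Cl-] | intermediate
4 | ethyl 3-oxo-4-(triphenylphosphoranylidene)butanoate | CCOC(=O)CC(=O)C=P(c1ccccc1)(c1ccccc1)c1ccccc1 | intermediate
5 | icosanoic acid | CCCCCCCCCCCCCCCCCCCC(=O)O | starting material
6 | icosanoyl chloride | CCCCCCCCCCCCCCCCCCCC(=O)Cl | intermediate
7 | N-methoxy-N-methylicosanamide | CCCCCCCCCCCCCCCCCCCC(=O)N(C)OC | intermediate
8 | vinylmagnesium bromide | C=C[Mg]Br | starting material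
9 | bromomagnesium alkoxide of 3-[methoxy(methyl)amino]docos-1-en-3-ol (tetrahedral Weinreb adduct) | CCCCCCCCCCCCCCCCCCCC(O[Mg]Br)(C=C)N(C)OC | intermediate
10 | docos-1-en-3-one | CCCCCCCCCCCCCCCCCCCC(=O)C=C | intermediate
11 | ethyl 5-oxo-2-[(triphenylphosphoranylidene)acetyl]tetracosanoate (racemic) | CCCCCCCCCCCCCCCCCCCC(=O)CCC(C(=O)OCC)C(=O)C=P(c1ccccc1)(c1ccccc1)c1ccccc1 | intermediate
12 | ethyl 4-nonadecyl-2-oxocyclohex-3-ene-1-carboxylate (racemic) | CCCCCCCCCCCCCCCCCCCC1=CC(=O)C(C(=O)OCC)CC1 | intermediate
13 | 4-nonadecyl-2-oxocyclohex-3-ene-1-carboxylic acid (racemic) | CCCCCCCCCCCCCCCCCCCC1=CC(=O)C(C(=O)O)CC1 | intermediate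
14 | 3-nonadecylcyclohex-2-en-1-one | CCCCCCCCCCCCCCCCCCCC1=CC(=O)CCC1 | target

**Step count**

Total steps: 6. Longest linear sequence: 4 steps (steps 3, 4, 5, 6; the ylide branch, steps 1, 2, 5, 6, is equally long).

**The three steps most likely to fail**

1. Step 5. The ring-closing olefination of a dialkyl ketone by an acyl-stabilised ylide may be slow. The open-chain adduct could then take up a second molecule of vinyl ketone, or the vinyl ketone could oligomerise under the strongly basic conditions. The fallback sets out from 10 and comes back to the route at 14. It is a Robinson-type annulation in which C–H acidity, not phosphorus, directs the ring closure. Commercial diethyl 3-oxopentanedioate, SMILES CCOC(=O)CC(=O)CC(=O)OCC, should add to 10 with catalytic NaOEt in EtOH/THF at 0 °C, conditions far milder than NaH, to give racemic diethyl 3-oxo-2-(3-oxodocosyl)pentanedioate F1. Piperidinium acetate in toluene with azeotropic removal of water should then close the ring by intramolecular Knoevenagel condensation of the remaining doubly activated CH2 onto the chain ketone, giving racemic diethyl 4-nonadecyl-2-oxocyclohex-3-ene-1,3-dicarboxylate F2. KOH in aqueous EtOH, then HCl and heat, should hydrolyse both esters to racemic 4-nonadecyl-2-oxocyclohex-3-ene-1,3-dicarboxylic acid F3, which loses both carboxyl groups to give 14. The carboxyl on the alkene carbon leaves after tautomerisation to the β,γ-unsaturated keto acid.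

2. Step 4. The released N,O-dimethylhydroxylamine or excess Grignard reagent may add in a conjugate sense to the new vinyl ketone during the quench, and the unhindered vinyl ketone may oligomerise on concentration or storage. The fallback sets out from 6, made from 5 as in the first half of step 3 and freed of solvent, and comes back to the route at 10. Treatment of 6 with ethylene and AlCl3 in CH2Cl2 at 0 °C, a Friedel–Crafts-type acylation of ethylene, should give the storable masked vinyl ketone 1-chlorodocosan-3-one F4. Et3N in Et2O at rt eliminates HCl from it just before use to give 10.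

3. Step 6. Saponification of the enolised β-keto ester may be slow, which leaves time for base-induced self-condensation of the enone or retro-Claisen ring opening. The fallback sets out from 2 and 10 and comes back to the route at 13 and then 14; it changes the ester to one that is removed by acid. Commercial tert-butyl 4-chloro-3-oxobutanoate, SMILES CC(C)(C)OC(=O)CC(=O)CCl, and 2 should give, as in step 1, [4-(tert-butoxy)-2,4-dioxobutyl]triphenylphosphonium chloride F5. Aqueous Na2CO3 should convert it into tert-butyl 3-oxo-4-(triphenylphosphoranylidene)butanoate F6. Annulation with 10 under the conditions of step 5 should pass through racemic tert-butyl 5-oxo-2-[(triphenylphosphoranylidene)acetyl]tetracosanoate F7 and give racemic tert-butyl 4-nonadecyl-2-oxocyclohex-3-ene-1-carboxylate F8. CF3CO2H in CH2Cl2 at rt cleaves the tert-butyl ester to acid 13, and warming in toluene decarboxylates 13 to 14 without any base.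

**Further compounds**

F1 | step 5 | diethyl 3-oxo-2-(3-oxodocosyl)pentanedioate (racemic) | CCCCCCCCCCCCCCCCCCCC(=O)CCC(C(=O)OCC)C(=O)CC(=O)OCC
F2 | step 5 | diethyl 4-nonadecyl-2-oxocyclohex-3-ene-1,3-dicarboxylate (racemic) | CCCCCCCCCCCCCCCCCCCC1=C(C(=O)OCC)C(=O)C(C(=O)OCC)CC1
F3 | step 5 | 4-nonadecyl-2-oxocyclohex-3-ene-1,3-dicarboxylic acid (racemic) | CCCCCCCCCCCCCCCCCCCC1=C(C(=O)O)C(=O)C(C(=O)O)CC1
F4 | step 4 | 1-chlorodocosan-3-one | CCCCCCCCCCCCCCCCCCCC(=O)CCCl
F5 | step 6 | [4-(tert-butoxy)-2,4-dioxobutyl]triphenylphosphonium chloride | CC(C)(C)OC(=O)CC(=O)C[P+](c1ccccc1)(c1ccccc1)c1ccccc1.[Cl-]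
F6 | step 6 | tert-butyl 3-oxo-4-(triphenylphosphoranylidene)butanoate | CC(C)(C)OC(=O)CC(=O)C=P(c1ccccc1)(c1ccccc1)c1ccccc1
F7 | step 6 | tert-butyl 5-oxo-2-[(triphenylphosphoranylidene)acetyl]tetracosanoate (racemic) | CCCCCCCCCCCCCCCCCCCC(=O)CCC(C(=O)OC(C)(C)C)C(=O)C=P(c1ccccc1)(c1ccccc1)c1ccccc1
F8 | step 6 | tert-butyl 4-nonadecyl-2-oxocyclohex-3-ene-1-carboxylate (racemic) | CCCCCCCCCCCCCCCCCCCC1=CC(=O)C(C(=O)OC(C)(C)C)CC1
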